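The six-membered cyclohexa-2,5-diene-1,4-dione ring is cut into three acyclic pieces: a terminal alkyne (C2 with its nonadecyl chain, and C3), a vinylcarbene ligand (C4, C5, C6) and one CO ligand (C1). A Dötz benzannulation of a β-silylvinyl(methoxy)carbene chromium complex with henicos-1-yne joins them in one operation, forming three C–C bonds and the only ring. It exploits the para relationship of the carbonyl carbons C1 and C4; as the ring has one substituent, either alkyne orientation gives the same quinone. Silicon leaves C6 for oxygen, and ceric ammonium nitrate in the same flask gives the quinone. Both precursors are made in one step each.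

Key step: step 3

Remark: the target has no stereocentre and no stereogenic double bond, so it is achiral and no step has to set configuration. Ring atoms are numbered C1 (C=O next to the chain-bearing carbon), C2 (chain), C3, C4 (C=O), C5, C6. Carbonyl ligands on chromium are written Cr=C=O in the SMILES.

Step 1
Reactants: 1 1-bromononadecane; 2 lithium acetylide–ethylenediamine complex
Product: 3 henicos-1-yne
Conditions: DMSO–THF, 15 °C → rt; then H2O
Reagents that add atoms: none
Why: SN2 alkylation of the acetylide carbanion by a primary bromide (acetylide alkylation) in a dipolar aprotic medium; the diamine complex delivers monolithium acetylide, so the terminal alkyne should form and no stereocentre arises.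

Step 2
Reactants: 4 (E)-(2-bromovinyl)trimethylsilane; 5 hexacarbonylchromium
Product: 8 pentacarbonyl[(E)-1-methoxy-3-(trimethylsilyl)prop-2-en-1-ylidene]chromium(0), via vinyllithium 6 (not isolated), via lithium acylchromate 7 (not isolated)
Conditions: t-BuLi (2 equiv), Et2O, −78 °C; then 5, −78 °C → rt; then Me3OBF4, CH2Cl2, 0 °C → rt
Reagents that add atoms: trimethyloxonium tetrafluoroborate, C[O+](C)C.F[B-](F)(F)F
Why: Fischer carbene synthesis: bromine–lithium exchange should retain the E double bond, the vinyllithium adds to a CO ligand of 5 to give acylchromate 7, and the hard oxonium salt methylates the acyl oxygen; no stereocentre is formed and the β-silyl group protects the complex against polymerisation.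

Step 3
Reactants: 8 pentacarbonyl[(E)-1-methoxy-3-(trimethylsilyl)prop-2-en-1-ylidene]chromium(0); 3 henicos-1-yne
Product: 11 2-nonadecyl-1,4-benzoquinone, via silyl dienone 9 (not isolated), via aryl silyl ether 10 (not isolated)
Conditions: THF, 50 °C, Ar; then (NH4)2Ce(NO3)6, aq HNO3 (0.1 M), THF–Et2O, rt
Reagents that add atoms: water, O
Why: After thermal loss of one CO from 8 the alkyne coordinates and inserts into the Cr=C bond (C3–C4 bond), a CO ligand inserts to give an η4-dienylketene (C1–C2 bond), and this closes to the chromium-bound dienone 9 (C1–C6 bond); the closest known reaction type is the Dötz benzannulation of alkenyl(alkoxy)carbene complexes, a formal [3+2+1] cycloaddition. The six-membered carbocycle is closed by a thermal 6π-electrocyclisation of the dienylketene on the metal, between ketene carbon C1 and the silyl-bearing carbon C6. The only new stereocentre, C6 of 9, is transient and racemic: a 1,3-shift of silicon from C6 to the carbonyl oxygen aromatises the ring to 10, so silicon serves as a traceless group that makes the otherwise polymerisation-prone parent vinyl complex usable. The step needs chemoselectivity for the six-membered ring over cyclobutenone, furan and cyclopentenone products and for one alkyne per metal, which alkenyl(methoxy)chromium complexes in THF at moderate concentration should give; the usual regioselectivity of a terminal alkyne (chain next to C1) is expected but not needed, because both orientations lead to the same monosubstituted quinone. Ceric ammonium nitrate then oxidises chromium off the arene, the labile aryl silyl ether is cleaved in the acidic medium, and two-electron oxidation with attack of water at C4 and loss of methanol should give the quinone. The target is achiral, so no stereocontrol is required.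

Compound list
1 | 1-bromononadecane | CCCCCCCCCCCCCCCCCCCBr | starting material
2 | lithium acetylide–ethylenediamine complex | [Li+].[C-]#C.NCCN | starting material
3 | henicos-1-yne (1-heneicosyne) | CCCCCCCCCCCCCCCCCCCC#C | intermediate
4 | (E)-(2-bromovinyl)trimethylsilane | C[Si](C)(C)/C=C/Br | starting material
5 | hexacarbonylchromium | O=C=[Cr](=C=O)(=C=O)(=C=O)(=C=O)=C=O | starting material
6 | (E)-[2-(trimethylsilyl)vinyl]lithium | C[Si](C)(C)/C=C/[Li] | intermediate (not isolated)
7 | lithium pentacarbonyl[(E)-1-oxido-3-(trimethylsilyl)prop-2-en-1-ylidene]chromate | [Li+].[O-]C(/C=C/[Si](C)(C)C)=[Cr](=C=O)(=C=O)(=C=O)(=C=O)=C=O | intermediate (not isolated)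
8 | pentacarbonyl[(E)-1-methoxy-3-(trimethylsilyl)prop-2-en-1-ylidene]chromium(0) | COC(/C=C/[Si](C)(C)C)=[Cr](=C=O)(=C=O)(=C=O)(=C=O)=C=O | intermediate
9 | 4-methoxy-2-nonadecyl-6-(trimethylsilyl)cyclohexa-2,4-dien-1-one (racemic, formed bound to Cr(CO)3; SMILES of the organic ligand) | CCCCCCCCCCCCCCCCCCCC1=CC(OC)=CC([Si](C)(C)C)C1=O | intermediate (not isolated)
10 | (4-methoxy-2-nonadecylphenoxy)trimethylsilane (formed bound to Cr(CO)3; SMILES of the organic ligand) | CCCCCCCCCCCCCCCCCCCc1cc(OC)ccc1O[Si](C)(C)C | intermediate (not isolated)
11 | 2-nonadecyl-1,4-benzoquinone (2-nonadecylcyclohexa-2,5-diene-1,4-dione) | CCCCCCCCCCCCCCCCCCCC1=CC(=O)C=CC1=O | target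

Total step count: 3. Longest linear sequence: 2 steps (step 1 or step 2, then step 3).

Steps most likely to fail

Step 3 (key step). In dienone 9 a hydrogen shift may compete with the shift of silicon, so that silicon stays on C6 and is carried into the quinone. The β-silylvinyl complex may also decompose, or take up a second alkyne, before CO insertion. The fallback sets out from 3, uses 5, and returns at 11. The ring is still closed last by a benzannulation, but the roles are exchanged so that the chain sits on a robust β-alkylalkenyl complex and no silicon migration is needed.
- Hydrozirconation of 3 with Cp2Zr(H)Cl and iodinolysis should give (E)-1-iodohenicos-1-ene F1.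
- Iodine–lithium exchange (t-BuLi), addition to 5 and O-methylation (Me3OBF4) should give pentacarbonyl[(E)-1-methoxydocos-2-en-1-ylidene]chromium(0) F2.
- Benzannulation of F2 with ethynyltrimethylsilane as an acetylene equivalent (THF, 50 °C, then air) should give 4-methoxy-2-nonadecyl-6-(trimethylsilyl)phenol F3.
- Ipso-protodesilylation (CF3CO2H, CH2Cl2) should give 4-methoxy-2-nonadecylphenol F4, and ceric ammonium nitrate oxidation of F4 leads to 11.
- The orientation of the silylalkyne does not matter, because silicon is removed before oxidation.

Step 2. Deprotonation next to bromine and elimination may compete with the bromine–lithium exchange, the E geometry may erode, and the acylate may be only partly O-alkylated. The fallback sets out from 5, does without 4, and returns at vinyllithium 6. Radical hydrostannation of ethynyltrimethylsilane (Bu3SnH, AIBN, 90 °C) should give (E)-tributyl[2-(trimethylsilyl)vinyl]stannane F5. Tin–lithium exchange with MeLi (THF, −78 → 0 °C) should then give 6 with retention and without excess strong base. 6 is added to 5 and methylated as in step 2.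

Step 1. The waxy bromide dissolves poorly in DMSO, so substitution may be slow, and E2 elimination to the terminal alkene or base-induced migration of the triple bond may compete. The fallback sets out from 1 and returns at 3. It replaces the SN2 reaction by a one-carbon homologation of an aldehyde. The Grignard reagent of 1 (Mg, THF) is formylated with DMF to icosanal F6. The Ohira–Bestmann reagent (dimethyl (1-diazo-2-oxopropyl)phosphonate, K2CO3, MeOH–THF) should convert F6 into 3.

Further compounds
F1 | step 3 | (E)-1-iodohenicos-1-ene | CCCCCCCCCCCCCCCCCCC/C=C/I
F2 | step 3 | pentacarbonyl[(E)-1-methoxydocos-2-en-1-ylidene]chromium(0) | CCCCCCCCCCCCCCCCCCC/C=C/C(OC)=[Cr](=C=O)(=C=O)(=C=O)(=C=O)=C=O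
F3 | step 3 | 4-methoxy-2-nonadecyl-6-(trimethylsilyl)phenol | CCCCCCCCCCCCCCCCCCCc1cc(OC)cc([Si](C)(C)C)c1O
F4 | step 3 | 4-methoxy-2-nonadecylphenol | CCCCCCCCCCCCCCCCCCCc1cc(OC)ccc1O
F5 | step 2 | (E)-tributyl[2-(trimethylsilyl)vinyl]stannane | CCCC[Sn](CCCC)(CCCC)/C=C/[Si](C)(C)C
F6 | step 1 | icosanal | CCCCCCCCCCCCCCCCCCCC=O
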